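## The problem

The target is a 2-aryl-4H-chromen-4-one: ring A (C4a to C8a) and ring C (O1, C2 to C4) share the C4a–C8a bond, and ring B sits on C2. Every position of ring C and five of the six positions of ring A are substituted. The five oxygen functions occur in three states: methyl ethers at C3 and C8, free phenols at C5 and C7, and a 3-methylbut-2-enyl (prenyl) ether at C4'. There is no stereocentre, so nothing has to be controlled or relayed; the one sp3 stereocentre met on the way (C8 of the open chain) is erased when ring C becomes aromatic. The prenyl ether is the fragile group: it ionises in strong acid, is lost or reduced under hydrogenolysis, and would not survive a persulfate oxidation followed by hot acid, so it has to enter late. The remaining selectivity problems are the placing of the C8 oxygen and the distinction of 7-OH (the most acidic phenol, para to the C4 carbonyl) from 4'-OH and from the chelated 5-OH. The enabling feature is the oxygen pattern of ring A: C5, C7 and C8a carry oxygen on alternate carbons and C4a carries the acyl carbon C4, the signature of three acetate units folded onto a starter made of ring B with C2 to C4. Without the C8 oxygen, ring A is a phloroglucinol that is symmetrical about C4a, so ring C can close onto either ortho oxygen with the same result, and C8 is then the position para to 5-OH, where a phenolate can be hydroxylated.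

## Retrosynthesis

**21 ⇒ 20 ⇒ 18 + 19 ⇒ 17.** The bonds cut are the O–C bond of the prenyl ether and the temporary 7-O acetal. The prenyl group goes first because it tolerates neither the oxidation and hot-acid sequence nor the hydrogenolysis that the earlier stages need. The neighbouring choice, carrying it on ring B from the start, would restrict every later step. Triol 17 is simpler by the whole side chain and has three phenols of graded acidity. The forward direction asks for acetal protection of the most acidic 7-OH (18), Williamson alkylation of 4'-OH with bromide 19 (20; the chelated 5-OH does not compete), and an acetal cleavage mild enough to spare the allylic ether (21).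

**17 ⇒ 16 ⇒ 15 ⇒ 13 ⇒ 12.** The cut is the C8–O bond with its methyl group, together with the two benzyl O–C bonds. Removing the C8 oxygen gives the symmetrical 5,7-dihydroxy pattern of 12. Keeping that oxygen through ring construction would desymmetrise ring A and open a 6-methoxy/8-methoxy ambiguity when ring C closes. C8 is para to 5-OH, so a phenolate-directed para-hydroxylation can place the oxygen. The forward sequence asks for:
- 7-O-benzylation (13), so that only the 5-phenolate directs and the new 8-OH becomes the only non-chelated phenol;
- Elbs oxidation (15);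
- selective 8-O-methylation (16);
- one hydrogenolysis that removes both benzyl groups (17).

**12 ⇒ 11 ⇒ 10 ⇒ 9.** This is the key cut: O1–C2 (ring C) and C4a–C8a (ring A). Classical neighbours cut C4–C4a (acylation of a preformed polyphenol) or C2–C3; both need a differentiated aromatic ring A as starting material. The polyketide cut instead takes ring A apart completely. Flavone 12 comes from diketone 11 by cyclodehydration, 11 from ketal 10 by unmasking, and acylphloroglucinol 10 from the open triketo ester 9 by Claisen closure of C6 onto the C1 ester. Compound 9 has no ring beyond ring B and one stereocentre that does not matter. The forward reaction must make the Claisen closure beat the aldol closure of C2 onto C7, and must keep the aryl ketone silent until acid is added.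

**9 ⇒ 8 + 7.** The cut is the C6–C7 bond of the chain. Cutting C4–C5 instead would require an acyl donor that itself contains an acidic 1,3-dicarbonyl unit and would quench the nucleophile. At C6–C7 the nucleophile is the terminal carbanion of trianion 8 and the electrophile is the simple ester 7. The ketal in 7 is essential: it removes the 1,3-dicarbonyl acidity next to the ester. The forward reaction asks that addition to the hindered but α-alkoxy-activated ester be faster than proton transfer.

**7 ⇒ 6 ⇒ 5 + 4, and 5 ⇒ 3.** The cuts are the two ketal C–O bonds and then the bond between the carbonyl carbon and the α-carbon of the β-keto ester (chain C9–C8). A crossed Claisen acylation of enolate 5 (from ester 3) with the non-enolisable acid chloride 4 gives 6 in one step. The 3-methoxy group of the target arrives already placed in 3, and ring B with its protected 4'-oxygen arrives in 4. Ketalisation of 6 to 7 is asked to stop at the ketal and not go on to the enol ether.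

**8 ⇒ 2 ⇒ 1.** Trianion 8 is the triply deprotonated diketo ester 2, and 2 is the ring-opened, deacetylated form of the bulk pyranone 1. One operation gives the six-carbon unit that becomes C4a, C5, C6, C7, C8 and C8a.

## Roads not taken

**Alternative 1:** The cut is C3–C4 and O1–C2, with ring A supplied as salicylaldehyde A1 (2-hydroxy-3-methoxy-4,6-bis(methoxymethoxy)benzaldehyde) and C2, C3 and ring B as the aryl methoxyalkyne A2.
- Forward key step: [Cp*RhCl2]2 with Cu(OAc)2 as oxidant activates the aldehyde C–H bond, the alkyne inserts into the acyl–rhodium bond and C–O reductive elimination closes ring C to give flavone A3. Loss of the two acetals from A3 would give 21 directly.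
- Merits: very convergent; the C8 methoxy group and the prenyl ether are in place before ring closure; no persulfate step. On step count after the building blocks this road is clearly better than the chosen one.
- Weak points: the insertion must put the aryl carbon next to oxygen and the methoxy carbon next to the carbonyl, and for an oxygen-polarised alkyne this sense is not secured. The ynol ether A2 hydrolyses easily and has to be made. A1 is a pentasubstituted arene whose own synthesis moves the C8 oxygen problem to the start. The last step still removes acetals in the presence of the prenyl ether.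
- Comparison: the chosen plan sets against the shorter count a ring closure whose regiochemistry cannot go wrong, commodity starting materials, and reaction types known for this substrate class.

**Alternative 2:** The cut is C4a–C4 and C4–C3, with carbon monoxide A6 as C4 between iodophenol A4 (2-iodo-6-methoxy-3,5-bis(methoxymethoxy)phenol) and the aryl methoxymethyl ketone A5.
- Forward key step: Pd(OAc)2 with Xantphos under A6 couples A4 with the enolate of A5 to give the open 1,3-diketone A7. Acid would then close ring C and remove the acetals, and hydrogenolysis would lead to 17.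
- Merits: three components are joined in one step; the C8 methoxy group is built in; A7 is the same kind of intermediate as 11, so the ring C closure is as secure as in the chosen route.
- Weak points: oxidative addition of zerovalent palladium to an electron-rich iodide with two ortho substituents and a free ortho phenol is slow. Direct α-arylation without insertion of A6, and capture of the acylpalladium by a phenol, both compete. The α-methoxy ketone enolate is hindered. A4 needs a regiocontrolled multistep synthesis.
- Comparison: the end of this route joins the chosen one at 17, so it saves the persulfate and methylation steps but not the final three. The chosen plan avoids the pentasubstituted iodophenol and an untested carbonylative coupling, at the price of a late, low-yielding oxidation.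

**Alternative 3:** The cut is C4–C4a and O1–C2, joining mono-phenol A8 (3,5-bis(benzyloxy)-2-methoxyphenol) with the α-methoxy β-keto ester 6 of the chosen route.
- Forward key step: Mentzer condensation, in which heating the two components neat at about 250 °C gives ortho C-acylation and cyclodehydration to flavone A9. Hydrogenolysis of A9 would give 17.
- Merits: this is the shortest way to 17 on paper. It needs no ketal, no chain extension, no persulfate oxidation and no separate methylation, and A8 has only one free ortho position, so a single flavone can form. In step economy it beats the chosen plan by about four operations.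
- Weak points: the pyrocondensation works best with free polyphenols; a mono-phenol carrying three ether groups is a poor partner. Attack of the phenol on the ketone instead of the ester leads to a coumarin. Benzyl aryl ethers are at risk at 250 °C. A8, a 1,2,3,5-tetraoxygenated benzene with three different oxygen states, needs its own multistep synthesis.
- Comparison: the chosen plan sets against this a ring formation under mild ionic conditions from acyclic material, with the oxygen differentiation done on the finished flavone by reactions that follow its inherent acidity order.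

Key step: step 5

Remark on the chemistry: acid chloride 4 is taken as a purchasable compound, and 9 and 11 are written as keto tautomers although they should be largely enolised.

## Route

Step 1
Reactants: 1 dehydroacetic acid (3-acetyl-4-hydroxy-6-methyl-2H-pyran-2-one)
Product: 2 methyl 3,5-dioxohexanoate
Conditions: Mg(OMe)2 (2 equiv), MeOH, reflux; then cold 2 M HCl
Reagents that add atoms: methanol, CO, delivered as magnesium methoxide Mg(OMe)2, C[O-].C[O-].[Mg+2]
Why: Methoxide opens the lactone and a retro-Claisen cleavage removes the C3 acetyl group as methyl acetate, while the magnesium chelate of the resulting 3,5-diketo ester enolate protects it from further cleavage; this ring opening with deacetylation is an established preparation of 2 from 1.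

Step 2
Reactants: 3 methyl methoxyacetate; 4 4-(benzyloxy)benzoyl chloride
Product: 6 rac-methyl 3-[4-(benzyloxy)phenyl]-2-methoxy-3-oxopropanoate, via lithium enolate of methyl methoxyacetate 5 (not isolated)
Conditions: 3 (1.1 equiv), LiN(SiMe3)2 (2.2 equiv), THF, −78 °C; then 4, −78 → 0 °C; aq. NH4Cl
Reagents that add atoms: none
Why: Crossed Claisen-type C-acylation of the preformed lithium ester enolate 5 by a non-enolisable aroyl chloride at low temperature; the second equivalent of amide base deprotonates the more acidic β-keto ester so that 5 is not wasted as a base, and the new stereocentre C2 is formed racemic (it is erased in step 5).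

Step 3
Reactants: 6 rac-methyl 3-[4-(benzyloxy)phenyl]-2-methoxy-3-oxopropanoate
Product: 7 rac-methyl 3-[4-(benzyloxy)phenyl]-2,3,3-trimethoxypropanoate
Conditions: Me3SiOMe (3 equiv), Me3SiOTf (10 mol %), CH2Cl2, −78 → −20 °C; pyridine quench
Reagents that add atoms: methoxytrimethylsilane, CO[Si](C)(C)C
Why: Silyl-triflate-catalysed ketalisation of a ketone with an alkoxysilane is driven by formation of the Si–O–Si bond and runs below −20 °C under kinetic control, so it should convert the hindered aryl ketone, whose oxocarbenium ion is stabilised by the 4-benzyloxyphenyl group, into the dimethyl ketal without the heating that favours loss of methanol to the conjugated enol ether; the ketal removes the 1,3-dicarbonyl acidity of C2.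

Step 4
Reactants: 2 methyl 3,5-dioxohexanoate; 7 rac-methyl 3-[4-(benzyloxy)phenyl]-2,3,3-trimethoxypropanoate
Product: 9 rac-methyl 9-[4-(benzyloxy)phenyl]-8,9,9-trimethoxy-3,5,7-trioxononanoate, via trilithium trianion of methyl 3,5-dioxohexanoate 8 (not isolated)
Conditions: 2 (1.7 equiv), LiN(i-Pr)2 (5.2 equiv), THF, 0 °C; then 7 (1.0 equiv), 0 °C → rt; AcOH, −20 °C; crude 9 used directly
Reagents that add atoms: none
Why: γ-Acylation of a 1,3,5-tricarbonyl polyanion: in 8 the terminal C6 carbanion is the least stabilised and most nucleophilic site and adds to the α-alkoxy-activated ester of 7, the standard chain extension to 3,5,7-triketo esters; the excess of 8 takes up the proton of the new C6 methylene, and the C8 centre stays racemic.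

Step 5
Reactants: 9 rac-methyl 9-[4-(benzyloxy)phenyl]-8,9,9-trimethoxy-3,5,7-trioxononanoate
Product: 12 2-[4-(benzyloxy)phenyl]-5,7-dihydroxy-3-methoxy-4H-chromen-4-one, via ketal-protected acylphloroglucinol 10 (not isolated), via 2-methoxy-1,3-diketone 11 (not isolated)
Conditions: Mg(OMe)2 (6 equiv), MeOH, 25 → 60 °C; then 3 M aq. HCl to pH < 1, 65 °C
Reagents that add atoms: none
Why: Mg(OMe)2 converts 9 into a chelated polyenolate in which C6, flanked by the C5 and C7 carbonyls, attacks the unhindered C1 ester carbonyl (6-exo-trig Claisen condensation, ring A, bond C4a–C8a in flavone numbering), and loss of methoxide with enolisation gives the magnesium salt of acylphloroglucinol 10. The closest known reaction type is the biomimetic Claisen cyclisation of 3,5,7-triketo esters to acylphloroglucinols under a magnesium alkoxide. The selectivity needed is Claisen closure over aldol closure of C2 onto C7; the ester terminus, magnesium chelation of the 3,5,7-trioxygen array and the branched, ketal-bearing C8 that shields the C7 carbonyl should secure it, while the ketal keeps the aryl ketone from acting as a further electrophile or acidifying C8. Aqueous HCl then ionises the ketal through an oxocarbenium ion stabilised by the 4-benzyloxyphenyl group and gives diketone 11 (direct capture of that cation by the phenol would lead to the same product). An ortho hydroxyl adds to the aroyl carbonyl (6-exo-trig, ring C, bond O1–C2) and the hemiketal loses water across C2–C3, as in the acid cyclodehydration of o-hydroxyaryl 1,3-diketones. Because the trihydroxyphenyl ring of 10 is symmetrical about the acylated carbon, both ortho hydroxyls give the same flavone. No stereocentre is formed, and the racemic C8 centre of 9 becomes the sp2 carbon C3. The benzyl ether and the C3 methoxy group should be stable to both stages.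

Step 6
Reactants: 12 2-[4-(benzyloxy)phenyl]-5,7-dihydroxy-3-methoxy-4H-chromen-4-one
Product: 13 7-(benzyloxy)-2-[4-(benzyloxy)phenyl]-5-hydroxy-3-methoxy-4H-chromen-4-one
Conditions: BnBr (1.1 equiv), K2CO3 (1.5 equiv), acetone, reflux
Reagents that add atoms: benzyl bromide, BrCc1ccccc1
Why: Williamson ether synthesis: 7-OH, para to the C4 carbonyl, is the most acidic phenol and is alkylated by one equivalent of halide under weak base, whereas 5-OH is held in a hydrogen bond to C4=O and stays free.

Step 7
Reactants: 13 7-(benzyloxy)-2-[4-(benzyloxy)phenyl]-5-hydroxy-3-methoxy-4H-chromen-4-one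
Product: 15 7-(benzyloxy)-2-[4-(benzyloxy)phenyl]-5,8-dihydroxy-3-methoxy-4H-chromen-4-one, via potassium flavon-8-yl sulfate 14 (not isolated)
Conditions: K2S2O8 (1.5 equiv), aq. KOH, pyridine, 0 → 20 °C; acidify to pH 4 and recover unchanged 13; then 2 M HCl, Na2SO3, 85 °C
Reagents that add atoms: potassium peroxodisulfate, [K+].[K+].[O-]S(=O)(=O)OOS(=O)(=O)[O-]
Why: Elbs persulfate oxidation: the 5-phenolate attacks a peroxide oxygen of the peroxodisulfate through its para carbon C8 (the ortho carbon C4a is substituted and C6 is only ortho), and acid hydrolysis of aryl sulfate 14 frees the 8-OH; this is the classical way from 5-hydroxy-7-alkoxyflavones to 5,8-dihydroxyflavones, and the benzyl ethers and the C3 methyl ether should tolerate cold alkali and brief warm dilute acid.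

Step 8
Reactants: 15 7-(benzyloxy)-2-[4-(benzyloxy)phenyl]-5,8-dihydroxy-3-methoxy-4H-chromen-4-one
Product: 16 7-(benzyloxy)-2-[4-(benzyloxy)phenyl]-5-hydroxy-3,8-dimethoxy-4H-chromen-4-one
Conditions: Me2SO4 (1.1 equiv), K2CO3, acetone, reflux
Reagents that add atoms: dimethyl sulfate, COS(=O)(=O)OC
Why: Partial Williamson methylation: the 8-OH is a free phenol, whereas the 5-OH is chelated to the C4 carbonyl and is not alkylated by about one equivalent of dimethyl sulfate under K2CO3.

Step 9
Reactants: 16 7-(benzyloxy)-2-[4-(benzyloxy)phenyl]-5-hydroxy-3,8-dimethoxy-4H-chromen-4-one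
Product: 17 5,7-dihydroxy-2-(4-hydroxyphenyl)-3,8-dimethoxy-4H-chromen-4-one
Conditions: H2 (1 atm), 10% Pd/C, EtOAc–MeOH, rt
Reagents that add atoms: none
Why: Catalytic hydrogenolysis of both benzyl aryl ethers; aryl methyl ethers and the conjugated C2=C3 bond of the chromone are inert at 1 atm and room temperature.

Step 10
Reactants: 17 5,7-dihydroxy-2-(4-hydroxyphenyl)-3,8-dimethoxy-4H-chromen-4-one
Product: 18 5-hydroxy-2-(4-hydroxyphenyl)-3,8-dimethoxy-7-(methoxymethoxy)-4H-chromen-4-one
Conditions: MOMCl (1.05 equiv), K2CO3 (1.1 equiv), acetone, 0 °C → rt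
Reagents that add atoms: chloromethyl methyl ether, COCCl
Why: Williamson-type acetalisation under limited base: with about one equivalent of K2CO3 the 7-phenolate (para to the C4 carbonyl) is formed in preference to the 4'-phenolate and the chelated 5-OH, the same order of reactivity that governs selective 7-O-alkylation of 5,7,4'-trihydroxyflavones.

Step 11
Reactants: 18 5-hydroxy-2-(4-hydroxyphenyl)-3,8-dimethoxy-7-(methoxymethoxy)-4H-chromen-4-one; 19 1-bromo-3-methylbut-2-ene (prenyl bromide)
Product: 20 5-hydroxy-3,8-dimethoxy-7-(methoxymethoxy)-2-{4-[(3-methylbut-2-en-1-yl)oxy]phenyl}-4H-chromen-4-one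
Conditions: 19 (1.3 equiv), K2CO3 (2 equiv), acetone, reflux
Reagents that add atoms: none
Why: Williamson SN2 alkylation of the only remaining non-chelated phenol by the primary allylic bromide 19; O-alkylation at the unsubstituted CH2 terminus is favoured in acetone with K2CO3, and the acetal and methyl ethers are stable to base.

Step 12
Reactants: 20 5-hydroxy-3,8-dimethoxy-7-(methoxymethoxy)-2-{4-[(3-methylbut-2-en-1-yl)oxy]phenyl}-4H-chromen-4-one
Product: 21 5,7-dihydroxy-3,8-dimethoxy-2-{4-[(3-methylbut-2-en-1-yl)oxy]phenyl}-4H-chromen-4-one
Conditions: HCl (0.5 M) in MeOH–THF, 25–40 °C, stopped at full conversion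
Reagents that add atoms: none
Why: Acid-catalysed methanolysis of the formaldehyde acetal through the methoxymethyl oxocarbenium ion, which forms far more readily than the prenyl cation from the aryl allylic ether under dilute acid near room temperature, so the acetal should be removed while the prenyl ether survives.

## Compound list

1 | dehydroacetic acid (3-acetyl-4-hydroxy-6-methyl-2H-pyran-2-one) | CC(=O)C1=C(O)C=C(C)OC1=O | starting material
2 | methyl 3,5-dioxohexanoate | COC(=O)CC(=O)CC(C)=O | intermediate
3 | methyl methoxyacetate | COCC(=O)OC | starting material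
4 | 4-(benzyloxy)benzoyl chloride | O=C(Cl)c1ccc(OCc2ccccc2)cc1 | starting material
5 | lithium 1,2-dimethoxyethen-1-olate (lithium enolate of 3) | [Li+].COC=C([O-])OC | intermediate
6 | rac-methyl 3-[4-(benzyloxy)phenyl]-2-methoxy-3-oxopropanoate | COC(=O)C(OC)C(=O)c1ccc(OCc2ccccc2)cc1 | intermediate
7 | rac-methyl 3-[4-(benzyloxy)phenyl]-2,3,3-trimethoxypropanoate | COC(=O)C(OC)C(OC)(OC)c1ccc(OCc2ccccc2)cc1 | intermediate
8 | trilithium salt of the 2,4,6-trianion of methyl 3,5-dioxohexanoate | [Li+].[Li+].[Li+].[CH2-]C(=O)[CH-]C(=O)[CH-]C(=O)OC | intermediate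
9 | rac-methyl 9-[4-(benzyloxy)phenyl]-8,9,9-trimethoxy-3,5,7-trioxononanoate | COC(=O)CC(=O)CC(=O)CC(=O)C(OC)C(OC)(OC)c1ccc(OCc2ccccc2)cc1 | intermediate
10 | rac-3-[4-(benzyloxy)phenyl]-2,3,3-trimethoxy-1-(2,4,6-trihydroxyphenyl)propan-1-one | COC(C(=O)c1c(O)cc(O)cc1O)C(OC)(OC)c1ccc(OCc2ccccc2)cc1 | intermediate
11 | rac-1-[4-(benzyloxy)phenyl]-2-methoxy-3-(2,4,6-trihydroxyphenyl)propane-1,3-dione | COC(C(=O)c1c(O)cc(O)cc1O)C(=O)c1ccc(OCc2ccccc2)cc1 | intermediate
12 | 2-[4-(benzyloxy)phenyl]-5,7-dihydroxy-3-methoxy-4H-chromen-4-one | COc1c(-c2ccc(OCc3ccccc3)cc2)oc2cc(O)cc(O)c2c1=O | intermediate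
13 | 7-(benzyloxy)-2-[4-(benzyloxy)phenyl]-5-hydroxy-3-methoxy-4H-chromen-4-one | COc1c(-c2ccc(OCc3ccccc3)cc2)oc2cc(OCc3ccccc3)cc(O)c2c1=O | intermediate
14 | potassium 7-(benzyloxy)-2-[4-(benzyloxy)phenyl]-5-hydroxy-3-methoxy-4-oxo-4H-chromen-8-yl sulfate | [K+].COc1c(-c2ccc(OCc3ccccc3)cc2)oc2c(OS(=O)(=O)[O-])c(OCc3ccccc3)cc(O)c2c1=O | intermediate
15 | 7-(benzyloxy)-2-[4-(benzyloxy)phenyl]-5,8-dihydroxy-3-methoxy-4H-chromen-4-one | COc1c(-c2ccc(OCc3ccccc3)cc2)oc2c(O)c(OCc3ccccc3)cc(O)c2c1=O | intermediate
16 | 7-(benzyloxy)-2-[4-(benzyloxy)phenyl]-5-hydroxy-3,8-dimethoxy-4H-chromen-4-one | COc1c(-c2ccc(OCc3ccccc3)cc2)oc2c(OC)c(OCc3ccccc3)cc(O)c2c1=O | intermediate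
17 | 5,7-dihydroxy-2-(4-hydroxyphenyl)-3,8-dimethoxy-4H-chromen-4-one | COc1c(-c2ccc(O)cc2)oc2c(OC)c(O)cc(O)c2c1=O | intermediate
18 | 5-hydroxy-2-(4-hydroxyphenyl)-3,8-dimethoxy-7-(methoxymethoxy)-4H-chromen-4-one | COCOc1cc(O)c2c(=O)c(OC)c(-c3ccc(O)cc3)oc2c1OC | intermediate
19 | 1-bromo-3-methylbut-2-ene (prenyl bromide) | CC(C)=CCBr | starting material
20 | 5-hydroxy-3,8-dimethoxy-7-(methoxymethoxy)-2-{4-[(3-methylbut-2-en-1-yl)oxy]phenyl}-4H-chromen-4-one | COCOc1cc(O)c2c(=O)c(OC)c(-c3ccc(OCC=C(C)C)cc3)oc2c1OC | intermediate
21 | 5,7-dihydroxy-3,8-dimethoxy-2-{4-[(3-methylbut-2-en-1-yl)oxy]phenyl}-4H-chromen-4-one | COc1c(-c2ccc(OCC=C(C)C)cc2)oc2c(OC)c(O)cc(O)c2c1=O | target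

## Step count and least certain steps

Total step count: 12. Longest linear sequence: 11 steps (steps 2 to 12, from 3 and 4 to 21).

**Step 5 (key step).** The chain may fold the other way, by aldol closure of C2 onto C7 leading to a resorcylate, or it may be cut by retro-Claisen attack of methoxide. The more heavily oxygenated C7–C9 end has not been tried in this cyclisation and may also lose methanol before ring A forms. The fallback gives up the chain folding and builds ring C on a preformed ring A by an Allan–Robinson condensation. It sets out from 4: half-hydrolysis (0.5 equiv water, pyridine) would give 4-(benzyloxy)benzoic anhydride F5. F5 would be heated at about 160 °C with Et3N and 2-methoxy-1-(2,4,6-trihydroxyphenyl)ethan-1-one F6, which is accessible by a Hoesch reaction. Brief treatment with KOH in aqueous methanol to cleave O-aroyl esters would then return to the route at 12.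

**Step 4.** Proton transfer from the α-position of ester 7 to trianion 8 may outrun addition to the hindered carbonyl; the resulting ester enolate would expel methoxide from the ketal and destroy the mask. The fallback replaces acylation by aldol addition and oxidation. It sets out from 7: reduction with i-Bu2AlH at −78 °C would give rac-3-[4-(benzyloxy)phenyl]-2,3,3-trimethoxypropanal F3. The far more electrophilic F3 should add 8 at −78 °C to give methyl 9-[4-(benzyloxy)phenyl]-7-hydroxy-8,9,9-trimethoxy-3,5-dioxononanoate F4. Oxidation of the secondary alcohol with the triacetoxy periodinane DMP would return to the route at 9.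

**Step 3.** The crowded dimethyl ketal may form slowly, or may lose methanol towards the ester-conjugated enol ether. The fallback changes the mask to a cyclic ketal, which has no such exit because ring opening is reversible. It sets out from 6: 1,2-bis(trimethylsilyloxy)ethane with catalytic Me3SiOTf would give rac-methyl 2-{2-[4-(benzyloxy)phenyl]-1,3-dioxolan-2-yl}-2-methoxyacetate F1. Acylation of 8 with F1 as in step 4 would give rac-methyl 8-{2-[4-(benzyloxy)phenyl]-1,3-dioxolan-2-yl}-8-methoxy-3,5,7-trioxooctanoate F2. Mg(OMe)2 followed by aqueous HCl as in step 5 would return to the route at 12.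

**Step 7.** Elbs oxidations usually stop at partial conversion. The hydroquinone product can be over-oxidised in the alkaline medium, the dibenzyl ether dissolves poorly in aqueous base, and prolonged alkali may open the pyranone. The fallback replaces phenolate oxidation by halogenation and copper-mediated C–O coupling. It sets out from 13:
- exhaustive methylation (excess Me2SO4, K2CO3) would give 7-(benzyloxy)-2-[4-(benzyloxy)phenyl]-3,5-dimethoxy-4H-chromen-4-one F7;
- iodination with N-iodosuccinimide and catalytic CF3CO2H, which for 5,7-dialkoxyflavones is expected at C8, would give 7-(benzyloxy)-2-[4-(benzyloxy)phenyl]-8-iodo-3,5-dimethoxy-4H-chromen-4-one F8;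
- Ullmann-type methoxylation (NaOMe, CuBr, DMF–MeOH, 110 °C) would give 7-(benzyloxy)-2-[4-(benzyloxy)phenyl]-3,5,8-trimethoxy-4H-chromen-4-one F9;
- BCl3 in CH2Cl2 (−78 → 0 °C), which cleaves benzyl aryl ethers and the methoxy group peri to the carbonyl, would return to the route at 17.

**Step 12.** The acid may ionise the aryl prenyl ether as well, with loss or cyclisation of the side chain, before the acetal is fully cleaved. The fallback uses a silyl group and fluoride, so that no acid meets the prenyl ether. It sets out from 17:
- i-Pr3SiCl (1.05 equiv) with imidazole in DMF at 0 °C should silylate the most acidic 7-OH to give 5-hydroxy-2-(4-hydroxyphenyl)-3,8-dimethoxy-7-[(triisopropylsilyl)oxy]-4H-chromen-4-one F10;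
- a Mitsunobu reaction with 3-methylbut-2-en-1-ol (PPh3, diisopropyl azodicarboxylate, THF), to which the chelated 5-OH is inert, would give 5-hydroxy-3,8-dimethoxy-2-{4-[(3-methylbut-2-en-1-yl)oxy]phenyl}-7-[(triisopropylsilyl)oxy]-4H-chromen-4-one F11;
- Bu4NF buffered with AcOH would return to the route at 21.

## Further compounds

F1 | step 3 | rac-methyl 2-{2-[4-(benzyloxy)phenyl]-1,3-dioxolan-2-yl}-2-methoxyacetate | COC(=O)C(OC)C1(c2ccc(OCc3ccccc3)cc2)OCCO1
F2 | step 3 | rac-methyl 8-{2-[4-(benzyloxy)phenyl]-1,3-dioxolan-2-yl}-8-methoxy-3,5,7-trioxooctanoate | COC(=O)CC(=O)CC(=O)CC(=O)C(OC)C1(c2ccc(OCc3ccccc3)cc2)OCCO1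
F3 | step 4 | rac-3-[4-(benzyloxy)phenyl]-2,3,3-trimethoxypropanal | O=CC(OC)C(OC)(OC)c1ccc(OCc2ccccc2)cc1
F4 | step 4 | methyl 9-[4-(benzyloxy)phenyl]-7-hydroxy-8,9,9-trimethoxy-3,5-dioxononanoate (racemic mixture of diastereomers) | COC(=O)CC(=O)CC(=O)CC(O)C(OC)C(OC)(OC)c1ccc(OCc2ccccc2)cc1
F5 | step 5 | 4-(benzyloxy)benzoic anhydride | O=C(OC(=O)c1ccc(OCc2ccccc2)cc1)c1ccc(OCc2ccccc2)cc1
F6 | step 5 | 2-methoxy-1-(2,4,6-trihydroxyphenyl)ethan-1-one | COCC(=O)c1c(O)cc(O)cc1O
F7 | step 7 | 7-(benzyloxy)-2-[4-(benzyloxy)phenyl]-3,5-dimethoxy-4H-chromen-4-one | COc1c(-c2ccc(OCc3ccccc3)cc2)oc2cc(OCc3ccccc3)cc(OC)c2c1=O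
F8 | step 7 | 7-(benzyloxy)-2-[4-(benzyloxy)phenyl]-8-iodo-3,5-dimethoxy-4H-chromen-4-one | COc1c(-c2ccc(OCc3ccccc3)cc2)oc2c(I)c(OCc3ccccc3)cc(OC)c2c1=O
F9 | step 7 | 7-(benzyloxy)-2-[4-(benzyloxy)phenyl]-3,5,8-trimethoxy-4H-chromen-4-one | COc1c(-c2ccc(OCc3ccccc3)cc2)oc2c(OC)c(OCc3ccccc3)cc(OC)c2c1=O
F10 | step 12 | 5-hydroxy-2-(4-hydroxyphenyl)-3,8-dimethoxy-7-[(triisopropylsilyl)oxy]-4H-chromen-4-one | COc1c(-c2ccc(O)cc2)oc2c(OC)c(O[Si](C(C)C)(C(C)C)C(C)C)cc(O)c2c1=O
F11 | step 12 | 5-hydroxy-3,8-dimethoxy-2-{4-[(3-methylbut-2-en-1-yl)oxy]phenyl}-7-[(triisopropylsilyl)oxy]-4H-chromen-4-one | COc1c(-c2ccc(OCC=C(C)C)cc2)oc2c(OC)c(O[Si](C(C)C)(C(C)C)C(C)C)cc(O)c2c1=O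
A1 | alternative 1 | 2-hydroxy-3-methoxy-4,6-bis(methoxymethoxy)benzaldehyde | COCOc1cc(OCOC)c(OC)c(O)c1C=O
A2 | alternative 1 | 1-(methoxyethynyl)-4-[(3-methylbut-2-en-1-yl)oxy]benzene | COC#Cc1ccc(OCC=C(C)C)cc1
A3 | alternative 1 | 3,8-dimethoxy-5,7-bis(methoxymethoxy)-2-{4-[(3-methylbut-2-en-1-yl)oxy]phenyl}-4H-chromen-4-one | COc1c(-c2ccc(OCC=C(C)C)cc2)oc2c(OC)c(OCOC)cc(OCOC)c2c1=O
A4 | alternative 2 | 2-iodo-6-methoxy-3,5-bis(methoxymethoxy)phenol | COCOc1cc(OCOC)c(OC)c(O)c1I
A5 | alternative 2 | 1-[4-(benzyloxy)phenyl]-2-methoxyethan-1-one | COCC(=O)c1ccc(OCc2ccccc2)cc1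
A6 | alternative 2 | carbon monoxide | [C-]#[O+]
A7 | alternative 2 | rac-3-[4-(benzyloxy)phenyl]-1-[2-hydroxy-3-methoxy-4,6-bis(methoxymethoxy)phenyl]-2-methoxypropane-1,3-dione | COC(C(=O)c1ccc(OCc2ccccc2)cc1)C(=O)c1c(O)c(OC)c(OCOC)cc1OCOC
A8 | alternative 3 | 3,5-bis(benzyloxy)-2-methoxyphenol | COc1c(O)cc(OCc2ccccc2)cc1OCc1ccccc1
A9 | alternative 3 | 5,7-bis(benzyloxy)-2-[4-(benzyloxy)phenyl]-3,8-dimethoxy-4H-chromen-4-one | COc1c(-c2ccc(OCc3ccccc3)cc2)oc2c(OC)c(OCc3ccccc3)cc(OCc3ccccc3)c2c1=O
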